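## Retrosynthetic overview

1. Target ⇒ 30, in which the C4 exocyclic methylene is stored as a β-silyl tertiary silyl ether (Peterson unmasking last); butenolide ⇒ α-hydroxy ketone 28 + Ph3P=C=C=O.
2. 1-OH/H-10 ⇒ hydroboration of a C1=C10 alkene; 6-OAc and 7,8-diol ⇒ Luche reduction and OsO4 on a C6 enone obtained by 1,3-transposition from the C8 ketone.
3. C9 quaternary center and C11 ⇒ deconjugative aldol of the Wieland–Miescher-type dienolate from 12 with chiral-pool aldehyde 14.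
4. Rings A and B, formed together with C5 ⇒ intramolecular Diels–Alder reaction of vinylallene 8; the allene ⇒ anti-SN2′ Negishi coupling of propargylic ester 7.
5. 7 ⇒ (S)-lactone 1 (L-glutamic acid pool). Ring order: A and B together (step 5), butenolide (step 20).

Assumption: 1 and 13 are bought (from L-glutamic and L-malic acid); compounds 15–32 use clerodane numbering (decalin C1–C10, C18 on C4, methyl C19 on C5, methyl C17 on C8, methyl C20 and chain C11–C16 on C9), α = face of the C5 methyl, β = the opposite face.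

## Route

Step 1
Reactants: 1 (S)-5-(hydroxymethyl)dihydrofuran-2(3H)-one
Product: 3 (S)-5-(2,2-dibromoethenyl)dihydrofuran-2(3H)-one, via aldehyde 2 (not isolated)
Conditions: (COCl)2, DMSO, Et3N, CH2Cl2, −78 °C; then CBr4, PPh3, CH2Cl2, 0 °C
Reagents that add atoms: carbon tetrabromide, BrC(Br)(Br)Br
Why: Swern oxidation followed directly by Corey–Fuchs (Ramirez) dibromo-olefination under neutral conditions, so the α-oxygenated stereocenter is not epimerised.

Step 2
Reactants: 3 (S)-5-(2,2-dibromoethenyl)dihydrofuran-2(3H)-one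
Product: 5 (S)-5-(prop-1-yn-1-yl)dihydrofuran-2(3H)-one, via bromoalkyne 4 (not isolated)
Conditions: DBU, DMSO, 15 °C; then MeZnCl, Pd(PPh3)4 (3 mol%), THF, rt
Reagents that add atoms: methylzinc chloride, C[Zn]Cl
Why: E2 dehydrobromination to the 1-bromoalkyne and Negishi coupling give the methylalkyne without a base strong enough to attack the lactone, and the stereocenter is not involved.

Step 3
Reactants: 5 (S)-5-(prop-1-yn-1-yl)dihydrofuran-2(3H)-one
Product: 6 (S)-6-hydroxy-2-methylnon-1-en-7-yn-3-one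
Conditions: isopropenyllithium (1.05 equiv, from 2-bromopropene and t-BuLi), THF, −78 °C; NH4Cl (aq), −78 °C
Reagents that add atoms: isopropenyllithium, [Li]C(C)=C
Why: Mono-addition of an organolithium to a γ-lactone (the lithium lactolate persists at −78 °C) gives the γ-hydroxy isopropenyl ketone without touching the carbinol center.

Step 4
Reactants: 6 (S)-6-hydroxy-2-methylnon-1-en-7-yn-3-one
Product: 7 (R)-8-methyl-7-oxonon-8-en-2-yn-4-yl 4-nitrobenzoate
Conditions: 4-nitrobenzoic acid, PPh3, DIAD, THF, 0 °C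
Reagents that add atoms: 4-nitrobenzoic acid, OC(=O)c1ccc(cc1)[N+](=O)[O-]
Why: Mitsunobu esterification inverts the propargylic carbinol (SN2), giving the (R)-ester whose configuration fixes the sense of the later chirality transfer and which serves as the leaving group.

Step 5
Reactants: 7 (R)-8-methyl-7-oxonon-8-en-2-yn-4-yl 4-nitrobenzoate
Product: 9 (S)-6-ethoxy-5,8a-dimethyl-3,7,8,8a-tetrahydronaphthalen-1(2H)-one, via vinylallene 8 (not isolated)
Conditions: CH2=C(OEt)ZnCl (1.5 equiv, from ethyl vinyl ether, t-BuLi, ZnCl2), Pd(PPh3)4 (5 mol%), THF, 0 °C → rt; then 45 °C; NaHCO3 (aq) work-up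
Reagents that add atoms: (1-ethoxyvinyl)zinc chloride, CCOC(=C)[Zn]Cl
Why: Anti-SN2′ oxidative addition of zerovalent palladium and Negishi coupling give the (aS)-vinylallene (center-to-axis transfer), whose intramolecular Diels–Alder reaction with the isopropenyl ketone forms rings A and B at once; the tether on the allene terminus leaves one diene face open, so the axis is relayed to the C5 quaternary center (S).

Step 6
Reactants: 9 (S)-6-ethoxy-5,8a-dimethyl-3,7,8,8a-tetrahydronaphthalen-1(2H)-one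
Product: 11 (4aS,5S)-5-hydroxy-1,4a-dimethyl-5-[(trimethylsilyl)methyl]-4,4a,5,6,7,8-hexahydronaphthalen-2(3H)-one, via carbinol 10 (not isolated)
Conditions: Me3SiCH2Li, CeCl3, THF, −78 °C; NH4Cl (aq); then oxalic acid (cat.), THF/H2O, 0 °C
Reagents that add atoms: (trimethylsilyl)methyllithium, [Li]C[Si](C)(C)C; water, O
Why: Organocerium 1,2-addition to the hindered C4 ketone, anti to the angular methyl, stores the future exocyclic methylene as a Peterson β-hydroxysilane, and mild enol ether hydrolysis gives the conjugated enone (the C4 configuration is of no consequence).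

Step 7
Reactants: 11 (4aS,5S)-5-hydroxy-1,4a-dimethyl-5-[(trimethylsilyl)methyl]-4,4a,5,6,7,8-hexahydronaphthalen-2(3H)-one
Product: 12 (1S,8aS)-5,8a-dimethyl-1,6-bis(triethylsilyloxy)-1-[(trimethylsilyl)methyl]-1,2,3,7,8,8a-hexahydronaphthalene
Conditions: TESOTf (2.5 equiv), Et3N, CH2Cl2, 0 °C → rt
Reagents that add atoms: triethylsilyl trifluoromethanesulfonate, CC[Si](CC)(CC)OS(=O)(=O)C(F)(F)F
Why: Soft enolisation and silylation under equilibrating conditions give the extended dienol silyl ether (C8=C9, C10=C1) and cap the tertiary alcohol, which blocks premature Peterson elimination.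

Step 8
Reactants: 13 (S)-2-(2,2-dimethyl-1,3-dioxolan-4-yl)ethan-1-ol
Product: 14 (S)-2-(2,2-dimethyl-1,3-dioxolan-4-yl)acetaldehyde
Conditions: Dess–Martin periodinane, NaHCO3, CH2Cl2, 0 °C → rt
Reagents that add atoms: none
Why: Buffered Dess–Martin oxidation of the primary alcohol leaves the acetonide and its stereocenter intact.

Step 9
Reactants: 12 bis-TES dienol ether; 14 (S)-2-(2,2-dimethyl-1,3-dioxolan-4-yl)acetaldehyde
Product: 17 C9-aldol 11-isobutyrate (8-ketone with C1=C10 alkene), via lithium dienolate 15 (not isolated), via lithium aldolate 16 (not isolated)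
Conditions: MeLi (1.05 equiv), THF, 0 °C; 14, −78 °C; then i-PrCOCl, −78 → 0 °C
Reagents that add atoms: isobutyryl chloride, CC(C)C(=O)Cl
Why: Deconjugative aldol addition in which the lithium dienolate reacts at its α-carbon C9 on the β face (anti to the C5 methyl) through a closed Zimmerman–Traxler chair with the ring bond anti to the new oxygen, setting C9 and C11 (R) and moving the alkene to C1=C10; the aldolate is trapped as the isobutyrate before retro-aldol.

Step 10
Reactants: 17 C9-aldol 11-isobutyrate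
Product: 18 6,7-didehydro-17 (C6=C7–C8=O enone)
Conditions: IBX (2.5 equiv), DMSO/toluene, 70 °C
Reagents that add atoms: none
Why: IBX dehydrogenation of a ketone that can enolise only toward C7 gives the enone.

Step 11
Reactants: 18 6,7-didehydro-17
Product: 19 8-methyl-8-hydroxy-Δ6 tertiary allylic alcohol
Conditions: MeLi, CeCl3, THF, −78 °C; NH4Cl (aq)
Reagents that add atoms: methyllithium, [Li]C
Why: Organocerium 1,2-addition brings in the C17 methyl while the ester is inert at −78 °C, and the new carbinol center is erased in the next step.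

Step 12
Reactants: 19 tertiary allylic alcohol
Product: 20 8-methyl-Δ7-en-6-one
Conditions: IBX, DMSO, 55 °C
Reagents that add atoms: 2-iodoxybenzoic acid (IBX), O=C1OI(=O)(O)c2ccccc12
Why: Oxidative 1,3-transposition of a cyclic tertiary allylic alcohol (Dauben-type, here with IBX) puts the carbonyl at C6 and the alkene at C7=C8.

Step 13
Reactants: 20 8-methyl-Δ7-en-6-one
Product: 21 6α-hydroxy-8-methyl-Δ7-ene
Conditions: NaBH4, CeCl3·7H2O, MeOH, −40 °C
Reagents that add atoms: none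
Why: Luche 1,2-reduction with hydride arriving on the β face, away from the adjacent axial C5 methyl, gives the 6α-alcohol (6R).

Step 14
Reactants: 21 6α-hydroxy-8-methyl-Δ7-ene
Product: 22 6α-acetate
Conditions: Ac2O, DMAP, pyridine, rt
Reagents that add atoms: acetic anhydride, CC(=O)OC(C)=O
Why: Standard DMAP-catalysed acetylation of the only free hydroxyl, with no stereocenter affected.

Step 15
Reactants: 22 6α-acetate
Product: 23 6α-acetoxy-7β,8β-diol
Conditions: OsO4 (5 mol%), NMO, acetone/H2O, rt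
Reagents that add atoms: OsO4, O=[Os](=O)(=O)=O; N-methylmorpholine N-oxide, C[N+]1([O-])CCOCC1; water, O
Why: Upjohn syn-dihydroxylation of C7=C8 on the β face, anti to the allylic acetate and to the axial C5 and C9 methyls, sets C7 (R) and C8 (S), while the C1=C10 alkene flanked by two quaternary carbons reacts far more slowly.

Step 16
Reactants: 23 6α-acetoxy-7β,8β-diol
Product: 24 7β-isobutyrate
Conditions: (i-PrCO)2O, DMAP, Et3N, CH2Cl2, rt
Reagents that add atoms: isobutyric anhydride, CC(C)C(=O)OC(=O)C(C)C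
Why: Acylation of the only secondary hydroxyl, the tertiary C8 hydroxyl being unreactive.

Step 17
Reactants: 24 7β-isobutyrate
Product: 26 1β-hydroxy trans-decalin, via alkylborane 25 (not isolated)
Conditions: BH3·SMe2, THF, 0 °C → rt; then NaBO3·4H2O, THF/H2O, rt
Reagents that add atoms: sodium perborate (NaBO3), [Na+].[O-]OB=O
Why: Hydroboration–oxidation adds H and B syn to the β face of C1=C10 (anti to the C5 and C9 methyls, as with Δ5-steroids), giving H-10β, the trans ring fusion and the equatorial 1β-hydroxyl (1S, 10S), and the perborate work-up spares the esters.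

Step 18
Reactants: 26 1β-hydroxy trans-decalin
Product: 27 13,16-diol
Conditions: PPTS, MeOH, rt
Reagents that add atoms: none
Why: Acid-catalysed transketalisation removes the acetonide while the hindered tertiary TES ether and the esters survive.

Step 19
Reactants: 27 13,16-diol
Product: 28 16-hydroxy-13-ketone
Conditions: [(neocuproine)Pd(OAc)]2(OTf)2 (5 mol%), 1,4-benzoquinone, MeCN/H2O, rt
Reagents that add atoms: none
Why: Chemoselective palladium-catalysed oxidation of a vicinal diol at its secondary hydroxyl gives the α-hydroxy ketone, the isolated hindered C1 hydroxyl reacting much more slowly.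

Step 20
Reactants: 28 16-hydroxy-13-ketone
Product: 30 butenolide with masked C4, via ester ylide 29 (not isolated)
Conditions: Ph3P=C=C=O, toluene, 80 °C
Reagents that add atoms: (triphenylphosphoranylidene)ketene, O=C=C=P(c1ccccc1)(c1ccccc1)c1ccccc1
Why: Bestmann ylide chemistry: the primary hydroxyl adds to the ketene ylide and intramolecular Wittig olefination of the ketone closes the 4-substituted butenolide, as in cardenolide synthesis.

Step 21
Reactants: 30 butenolide with masked C4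
Product: 32 target CNP0325163.2, via tertiary alcohol 31 (not isolated)
Conditions: HF·pyridine, THF, 0 °C → rt
Reagents that add atoms: none
Why: HF cleaves the tertiary TES ether and acid-promoted Peterson elimination of the β-hydroxysilane releases the C4 exocyclic methylene without touching the three esters.

## Compound list

1 | (S)-5-(hydroxymethyl)dihydrofuran-2(3H)-one | O=C1CC[C@@H](CO)O1 | starting material
2 | (S)-5-oxotetrahydrofuran-2-carbaldehyde | O=C1CC[C@@H](C=O)O1 | intermediate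
3 | (S)-5-(2,2-dibromoethenyl)dihydrofuran-2(3H)-one | O=C1CC[C@@H](C=C(Br)Br)O1 | intermediate
4 | (S)-5-(bromoethynyl)dihydrofuran-2(3H)-one | O=C1CC[C@@H](C#CBr)O1 | intermediate
5 | (S)-5-(prop-1-yn-1-yl)dihydrofuran-2(3H)-one | O=C1CC[C@@H](C#CC)O1 | intermediate
6 | (S)-6-hydroxy-2-methylnon-1-en-7-yn-3-one | C=C(C)C(=O)CC[C@H](O)C#CC | intermediate
7 | (R)-8-methyl-7-oxonon-8-en-2-yn-4-yl 4-nitrobenzoate | C=C(C)C(=O)CC[C@@H](OC(=O)c1ccc(cc1)[N+](=O)[O-])C#CC | intermediate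
8 | (aS)-9-ethoxy-2,8-dimethyldeca-1,6,7,9-tetraen-3-one | C=C(C)C(=O)CCC([H])=[C@@]=C(C)C(OCC)=C | intermediate
9 | (S)-6-ethoxy-5,8a-dimethyl-3,7,8,8a-tetrahydronaphthalen-1(2H)-one | O=C1CCC=C2[C@]1(C)CCC(OCC)=C2C | intermediate
10 | (1S,8aS)-6-ethoxy-5,8a-dimethyl-1-[(trimethylsilyl)methyl]-1,2,3,7,8,8a-hexahydronaphthalen-1-ol | C[Si](C)(C)C[C@]1(O)CCC=C2[C@]1(C)CCC(OCC)=C2C | intermediate
11 | (4aS,5S)-5-hydroxy-1,4a-dimethyl-5-[(trimethylsilyl)methyl]-4,4a,5,6,7,8-hexahydronaphthalen-2(3H)-one | C[Si](C)(C)C[C@]1(O)CCCC2=C(C)C(=O)CC[C@]12C | intermediate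
12 | (1S,8aS)-5,8a-dimethyl-1,6-bis(triethylsilyloxy)-1-[(trimethylsilyl)methyl]-1,2,3,7,8,8a-hexahydronaphthalene | C[Si](C)(C)C[C@]1(O[Si](CC)(CC)CC)CCC=C2[C@]1(C)CCC(O[Si](CC)(CC)CC)=C2C | intermediate
13 | (S)-2-(2,2-dimethyl-1,3-dioxolan-4-yl)ethan-1-ol | CC1(C)OC[C@H](CCO)O1 | starting material
14 | (S)-2-(2,2-dimethyl-1,3-dioxolan-4-yl)acetaldehyde | CC1(C)OC[C@H](CC=O)O1 | intermediate
15 | lithium dienolate of 12 (C8–OLi, C8=C9 and C10=C1; 4α-OTES, 4β-CH2SiMe3) | C[Si](C)(C)C[C@]1(O[Si](CC)(CC)CC)CCC=C2[C@]1(C)CCC(O[Li])=C2C | intermediate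
16 | lithium 11-alkoxide of the aldol adduct: 9β-[(1R)-2-((4S)-2,2-dimethyl-1,3-dioxolan-4-yl)-1-(lithiooxy)ethyl]-5α,9α-dimethyl-4α-triethylsilyloxy-4β-(trimethylsilylmethyl)-Δ1(10)-octalin-8-one | C[Si](C)(C)C[C@]1(O[Si](CC)(CC)CC)CCC=C2[C@]1(C)CCC(=O)[C@@]2(C)[C@@H](C[C@H]3COC(C)(C)O3)O[Li] | intermediate
17 | C9-aldol 11-isobutyrate: 9β-[(1R)-2-((4S)-2,2-dimethyl-1,3-dioxolan-4-yl)-1-isobutyryloxyethyl]-5α,9α-dimethyl-4α-triethylsilyloxy-4β-(trimethylsilylmethyl)-Δ1(10)-octalin-8-one | C[Si](C)(C)C[C@]1(O[Si](CC)(CC)CC)CCC=C2[C@]1(C)CCC(=O)[C@@]2(C)[C@@H](C[C@H]3COC(C)(C)O3)OC(=O)C(C)C | intermediate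
18 | 6,7-didehydro-17 (C6=C7–C8=O enone, C1=C10 retained) | C[Si](C)(C)C[C@]1(O[Si](CC)(CC)CC)CCC=C2[C@]1(C)C=CC(=O)[C@@]2(C)[C@@H](C[C@H]3COC(C)(C)O3)OC(=O)C(C)C | intermediate
19 | 8-methyl-8-hydroxy-Δ6 tertiary allylic alcohol (8β-methyl, 8α-OH drawn; the 8-epimer is equally usable) | C[Si](C)(C)C[C@]1(O[Si](CC)(CC)CC)CCC=C2[C@]1(C)C=C[C@](C)(O)[C@@]2(C)[C@@H](C[C@H]3COC(C)(C)O3)OC(=O)C(C)C | intermediate
20 | 8-methyl-Δ7-en-6-one (C1=C10 retained) | C[Si](C)(C)C[C@]1(O[Si](CC)(CC)CC)CCC=C2[C@]1(C)C(=O)C=C(C)[C@@]2(C)[C@@H](C[C@H]3COC(C)(C)O3)OC(=O)C(C)C | intermediate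
21 | 6α-hydroxy-8-methyl-Δ7-ene (6R) | C[Si](C)(C)C[C@]1(O[Si](CC)(CC)CC)CCC=C2[C@]1(C)[C@H](O)C=C(C)[C@@]2(C)[C@@H](C[C@H]3COC(C)(C)O3)OC(=O)C(C)C | intermediate
22 | 6α-acetate of 21 | C[Si](C)(C)C[C@]1(O[Si](CC)(CC)CC)CCC=C2[C@]1(C)[C@H](OC(C)=O)C=C(C)[C@@]2(C)[C@@H](C[C@H]3COC(C)(C)O3)OC(=O)C(C)C | intermediate
23 | 6α-acetoxy-7β,8β-dihydroxy-8α-methyl compound (C1=C10 retained) | C[Si](C)(C)C[C@]1(O[Si](CC)(CC)CC)CCC=C2[C@]1(C)[C@H](OC(C)=O)[C@@H](O)[C@@](C)(O)[C@@]2(C)[C@@H](C[C@H]3COC(C)(C)O3)OC(=O)C(C)C | intermediate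
24 | 7β-isobutyrate of 23 | C[Si](C)(C)C[C@]1(O[Si](CC)(CC)CC)CCC=C2[C@]1(C)[C@H](OC(C)=O)[C@@H](OC(=O)C(C)C)[C@@](C)(O)[C@@]2(C)[C@@H](C[C@H]3COC(C)(C)O3)OC(=O)C(C)C | intermediate
25 | 1β-boryl (BH2), 10β-H trans-decalin from 24 | C[Si](C)(C)C[C@]1(O[Si](CC)(CC)CC)CC[C@H](B)[C@@H]2[C@]1(C)[C@H](OC(C)=O)[C@@H](OC(=O)C(C)C)[C@@](C)(O)[C@@]2(C)[C@@H](C[C@H]3COC(C)(C)O3)OC(=O)C(C)C | intermediate
26 | 1β-hydroxy trans-decalin (1S, 10S; acetonide side chain) | C[Si](C)(C)C[C@]1(O[Si](CC)(CC)CC)CC[C@H](O)[C@@H]2[C@]1(C)[C@H](OC(C)=O)[C@@H](OC(=O)C(C)C)[C@@](C)(O)[C@@]2(C)[C@@H](C[C@H]3COC(C)(C)O3)OC(=O)C(C)C | intermediate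
27 | 13,16-diol (13S) from 26 | C[Si](C)(C)C[C@]1(O[Si](CC)(CC)CC)CC[C@H](O)[C@@H]2[C@]1(C)[C@H](OC(C)=O)[C@@H](OC(=O)C(C)C)[C@@](C)(O)[C@@]2(C)[C@@H](C[C@H](O)CO)OC(=O)C(C)C | intermediate
28 | 16-hydroxy-13-ketone | C[Si](C)(C)C[C@]1(O[Si](CC)(CC)CC)CC[C@H](O)[C@@H]2[C@]1(C)[C@H](OC(C)=O)[C@@H](OC(=O)C(C)C)[C@@](C)(O)[C@@]2(C)[C@@H](CC(=O)CO)OC(=O)C(C)C | intermediate
29 | 16-O-[(triphenylphosphoranylidene)acetyl] ester of 28 | C[Si](C)(C)C[C@]1(O[Si](CC)(CC)CC)CC[C@H](O)[C@@H]2[C@]1(C)[C@H](OC(C)=O)[C@@H](OC(=O)C(C)C)[C@@](C)(O)[C@@]2(C)[C@@H](CC(=O)COC(=O)C=P(c3ccccc3)(c3ccccc3)c3ccccc3)OC(=O)C(C)C | intermediate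
30 | 13-en-15,16-olide with 4α-triethylsilyloxy and 4β-(trimethylsilylmethyl) | C[Si](C)(C)C[C@]1(O[Si](CC)(CC)CC)CC[C@H](O)[C@@H]2[C@]1(C)[C@H](OC(C)=O)[C@@H](OC(=O)C(C)C)[C@@](C)(O)[C@@]2(C)[C@@H](CC3=CC(=O)OC3)OC(=O)C(C)C | intermediate
31 | 4α-hydroxy-4β-(trimethylsilylmethyl) analogue of 30 | C[Si](C)(C)C[C@]1(O)CC[C@H](O)[C@@H]2[C@]1(C)[C@H](OC(C)=O)[C@@H](OC(=O)C(C)C)[C@@](C)(O)[C@@]2(C)[C@@H](CC3=CC(=O)OC3)OC(=O)C(C)C | intermediate
32 | CNP0325163.2 (1S,5S,6S,7R,8S,9R,10R,11R) | C=C1CC[C@H](O)[C@@H]2[C@]1(C)[C@H](OC(C)=O)[C@@H](OC(=O)C(C)C)[C@@](C)(O)[C@@]2(C)[C@@H](CC1=CC(=O)OC1)OC(=O)C(C)C | target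

## Step count and risks

Total step count: 21. Longest linear sequence: 20 steps (1 → 32 through steps 1–7 and 9–21).

Most likely to fail:

First, step 5. The allenylpalladium intermediate can partly racemise or couple at the propargylic carbon, and the hydroxy enone series 6 and 7 is prone to polymerise. The fallback sets out from 5 and comes back at 9. The lactone is opened with Me(MeO)NH·HCl and Me3Al to (S)-4-hydroxy-N-methoxy-N-methylhept-5-ynamide F1. Mitsunobu inversion with 4-nitrobenzoic acid gives (R)-7-[methoxy(methyl)amino]-7-oxohept-2-yn-4-yl 4-nitrobenzoate F2. Stoichiometric anti-SN2′ substitution with lithium bis(1-ethoxyvinyl)cuprate (from 1-ethoxyvinyllithium and CuI, THF, −78 °C) gives (aS)-7-ethoxy-N-methoxy-N,6-dimethylocta-4,5,7-trienamide F3 while no enone is present. Isopropenylmagnesium bromide then releases vinylallene 8, which cyclises to 9.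

Second, step 9. At this crowded quaternary center the dienolate may attack through its γ-carbon, aldehyde 14 may be enolised, the adduct may revert, or the C11 ratio may be poor. The fallback sets out from 12 and 14 and comes back at 17. Aldehyde 14 is oxidised (NaClO2, NaH2PO4, 2-methyl-2-butene) to (S)-2-(2,2-dimethyl-1,3-dioxolan-4-yl)acetic acid F4 and activated with carbonyldiimidazole as 1-[(S)-2-(2,2-dimethyl-1,3-dioxolan-4-yl)acetyl]imidazole F5. The lithium dienolate 15 is C-acylated at C9 by it, irreversibly and without forming the C11 center, to give the 9β-acyl β-diketone F6. Reduction of the exocyclic carbonyl with Zn(BH4)2 under chelation control gives the free 11R aldol F7, and isobutyric anhydride with DMAP gives 17.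

Third, step 17. The C1=C10 alkene lies between two quaternary carbons and may need forcing conditions under which BH3 begins to reduce the esters. The fallback sets out from 24 and comes back at 26. Dimethyldioxirane (acetone, 0 °C) epoxidises the alkene on the β face to the 1β,10β-epoxide of 24 F8. Cp2TiCl (trivalent titanium, from Cp2TiCl2 and Mn) with 1,4-cyclohexadiene opens it homolytically at C10, and hydrogen-atom transfer to the tertiary radical on the β face gives 26.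

## Further compounds

F1 | step 5 | (S)-4-hydroxy-N-methoxy-N-methylhept-5-ynamide | CC#C[C@@H](O)CCC(=O)N(C)OC
F2 | step 5 | (R)-7-[methoxy(methyl)amino]-7-oxohept-2-yn-4-yl 4-nitrobenzoate | CC#C[C@H](OC(=O)c1ccc(cc1)[N+](=O)[O-])CCC(=O)N(C)OC
F3 | step 5 | (aS)-7-ethoxy-N-methoxy-N,6-dimethylocta-4,5,7-trienamide | C=C(OCC)C(C)=[C@@]=C([H])CCC(=O)N(C)OC
F4 | step 9 | (S)-2-(2,2-dimethyl-1,3-dioxolan-4-yl)acetic acid | CC1(C)OC[C@H](CC(=O)O)O1
F5 | step 9 | 1-[(S)-2-(2,2-dimethyl-1,3-dioxolan-4-yl)acetyl]imidazole | CC1(C)OC[C@H](CC(=O)n2ccnc2)O1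
F6 | step 9 | 9β-[2-((4S)-2,2-dimethyl-1,3-dioxolan-4-yl)acetyl]-5α,9α-dimethyl-4α-triethylsilyloxy-4β-(trimethylsilylmethyl)-Δ1(10)-octalin-8-one | C[Si](C)(C)C[C@]1(O[Si](CC)(CC)CC)CCC=C2[C@]1(C)CCC(=O)[C@@]2(C)C(=O)C[C@H]3COC(C)(C)O3
F7 | step 9 | free 11R aldol (17 without the isobutyryl group) | C[Si](C)(C)C[C@]1(O[Si](CC)(CC)CC)CCC=C2[C@]1(C)CCC(=O)[C@@]2(C)[C@@H](C[C@H]3COC(C)(C)O3)O
F8 | step 17 | 1β,10β-epoxide of 24 | C[Si](C)(C)C[C@]1(O[Si](CC)(CC)CC)CC[C@@H]3O[C@]32[C@]1(C)[C@H](OC(C)=O)[C@@H](OC(=O)C(C)C)[C@@](C)(O)[C@@]2(C)[C@@H](C[C@H]4COC(C)(C)O4)OC(=O)C(C)C
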